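**Retrosynthetic overview**
Numbering (cembrane): carbocycle C1–C14 with C1 = lactone CH, C3 and C9 = carbinols, C4=C5 (E), C7=C8 (Z), C11 = CHOAc, C12 = C(Me)O; the seven-membered lactone ring is O–C16(=O)–C15(=C17H2)–C1–C14–C13–C12.
Enabling feature: in that lactone ring the ring oxygen sits on the tertiary C12, anti to the C11 oxygen, and C15 sits on C1, which is β to the oxygenated C3. C11/C12 are therefore the retron of an (11R,12R)-epoxide opened with inversion, and C1 is the β-carbon of a C1=C2–C3 enal; a malonate (carbon nucleophile C15, ester oxygen as oxygen nucleophile) is annulated across this 1,4-bis-electrophile in one pot.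
Disconnections: C15=C17 by decarboxylative methylenation of a C15 carboxyl; C3–C4 by Nozaki–Hiyama–Kishi macrocyclisation, then oxidation and CBS reduction for 3S; lactone by the annulation on an acyclic enal–epoxide; C7=C8 by Z-selective Wittig olefination of an α-silyloxy methyl ketone; C9, C11 and C12 by one Shi oxidation of a silyl enol ether/olefin made by carboalumination and conjugate addition.
Ring order: seven-membered lactone first (step 10), 14-membered carbocycle second (step 12).

Key step: step 10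

Remark: enol ether 5 is expected Z-rich and is drawn as Z; compounds 21 to 28 are C15 epimer mixtures (centre erased in step 16); malonate 20 is taken as not commercial and is made in step 9.

**Step 1**
Reactants: 1 hex-5-en-1-yne; 2 but-3-en-2-one
Product: 5 trimethyl{[(2Z,5E)-6-methyldeca-2,5,9-trien-2-yl]oxy}silane, via alkenylalane 3 (not isolated), via aluminium enolate 4 (not isolated)
Conditions: Me3Al, Cp2ZrCl2 (cat.), CH2Cl2, rt; then 2, copper thiophene-2-carboxylate Cu(O2CC4H3S) (cat.), THF, −30 °C; then Me3SiOTf, −78 °C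
Reagents that add atoms: trimethylaluminium, C[Al](C)C; trimethylsilyl trifluoromethanesulfonate, C[Si](C)(C)OS(=O)(=O)C(F)(F)F
Why: Negishi carboalumination (syn addition of Me–Al across the terminal alkyne, methyl to the internal carbon) gives the E-alkenylalane, copper-catalysed conjugate addition transfers the alkenyl group to the enone β-carbon with retention of geometry, and O-silylation of the aluminium enolate fixes the enol ether regiospecifically towards C9.

**Step 2**
Reactants: 5 trimethyl{[(2Z,5E)-6-methyldeca-2,5,9-trien-2-yl]oxy}silane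
Product: 7 (3R)-4-[(2R,3R)-3-(but-3-en-1-yl)-3-methyloxiran-2-yl]-3-hydroxybutan-2-one, via bis-epoxide 6 (not isolated)
Conditions: D-fructose-derived Shi ketone (30 mol %), KHSO5 (Oxone), K2CO3, Bu4NHSO4, MeCN/CH2(OMe)2/aq. Na2B4O7 buffer (pH 10.5), 0 °C; aqueous NaHCO3 work-up
Reagents that add atoms: potassium peroxymonosulfate, [K+].[O-]S(=O)(=O)OO
Why: Shi epoxidation, in which the chiral dioxirane should attack both electron-rich trisubstituted olefins through the spiro transition state with the same enantioface preference (the one that gives R,R-epoxides from E-trisubstituted olefins), setting 11R,12R in the epoxide and 9R in the α-hydroxy ketone released when the silyloxy epoxide collapses on work-up, while the monosubstituted olefin is too unreactive to compete.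

**Step 3**
Reactants: 7 (3R)-4-[(2R,3R)-3-(but-3-en-1-yl)-3-methyloxiran-2-yl]-3-hydroxybutan-2-one
Product: 8 (3R)-4-[(2R,3R)-3-(but-3-en-1-yl)-3-methyloxiran-2-yl]-3-[(tert-butyldimethylsilyl)oxy]butan-2-one
Conditions: TBSCl, imidazole, DMF, rt
Reagents that add atoms: tert-butyldimethylsilyl chloride, CC(C)(C)[Si](C)(C)Cl
Why: Imidazole-promoted silylation of the ketol hydroxyl under conditions too mild to enolise the ketone or open the epoxide keeps the 9R centre and masks O9 as a poorly nucleophilic silyl ether for step 10.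

**Step 4**
Reactants: 9 pent-3-yn-1-ol
Product: 11 (3E)-4-iodopent-3-en-1-ol, via alkenylzirconocene 10 (not isolated)
Conditions: Cp2Zr(H)Cl (2.5 equiv), THF, rt; then I2, 0 °C
Reagents that add atoms: iodine, II
Why: Hydrozirconation adds Zr–H syn across the alkyne with zirconium settling, under equilibration with excess Cp2Zr(H)Cl, on the less hindered methyl-bearing carbon, and iodinolysis with retention gives the E-alkenyl iodide.

**Step 5**
Reactants: 11 (3E)-4-iodopent-3-en-1-ol
Product: 12 (2E)-2,5-diiodopent-2-ene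
Conditions: I2, PPh3, imidazole, CH2Cl2, 0 °C to rt
Reagents that add atoms: iodine, II
Why: Appel-type iodination converts the primary alcohol into the iodide by SN2 displacement of the oxyphosphonium group without touching the alkenyl iodide.

**Step 6**
Reactants: 12 (2E)-2,5-diiodopent-2-ene
Product: 13 [(3E)-4-iodopent-3-en-1-yl]triphenylphosphonium iodide
Conditions: PPh3, MeCN, 80 °C
Reagents that add atoms: triphenylphosphine, c1ccc(cc1)P(c1ccccc1)c1ccccc1
Why: SN2 quaternisation of PPh3 by the primary alkyl iodide gives the Wittig salt, the alkenyl iodide being inert without a transition metal.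

**Step 7**
Reactants: 13 [(3E)-4-iodopent-3-en-1-yl]triphenylphosphonium iodide; 8 (3R)-4-[(2R,3R)-3-(but-3-en-1-yl)-3-methyloxiran-2-yl]-3-[(tert-butyldimethylsilyl)oxy]butan-2-one
Product: 15 tert-butyl{[(2R,3Z,6E)-1-[(2R,3R)-3-(but-3-en-1-yl)-3-methyloxiran-2-yl]-7-iodo-3-methylocta-3,6-dien-2-yl]oxy}dimethylsilane, via phosphorus ylide 14 (not isolated)
Conditions: 13, NaN(SiMe3)2, THF, −78 to 0 °C; then 8, −78 °C to rt
Reagents that add atoms: none
Why: Wittig olefination of an α-oxygenated methyl ketone with a non-stabilised ylide, the known Z-selective case for α-alkoxy and α-silyloxy ketones, should place the incoming C6 chain cis to the oxygenated C9 and give the 7Z-trisubstituted olefin, while epoxide and alkenyl iodide are inert to the ylide.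

**Step 8**
Reactants: 15 tert-butyl{[(2R,3Z,6E)-1-[(2R,3R)-3-(but-3-en-1-yl)-3-methyloxiran-2-yl]-7-iodo-3-methylocta-3,6-dien-2-yl]oxy}dimethylsilane; 16 (2E)-but-2-enal
Product: 17 (2E)-5-[(2R,3R)-3-{(2R,3Z,6E)-2-[(tert-butyldimethylsilyl)oxy]-7-iodo-3-methylocta-3,6-dien-1-yl}-2-methyloxiran-2-yl]pent-2-enal
Conditions: 16 (5 equiv), RuCl2(H2IMes)(=CH-C6H4-2-OiPr) (second-generation Hoveyda–Grubbs catalyst, 5 mol %), CH2Cl2, 40 °C
Reagents that add atoms: none
Why: Olefin cross-metathesis of the only monosubstituted olefin with crotonaldehyde should give the thermodynamically favoured E-enal, the trisubstituted olefins and the alkenyl iodide being too hindered to enter the catalytic cycle.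

**Step 9**
Reactants: 18 3-(tert-butoxy)-3-oxopropanoic acid; 19 2-(trimethylsilyl)ethanol
Product: 20 tert-butyl 2-(trimethylsilyl)ethyl propanedioate
Conditions: DCC, DMAP (cat.), CH2Cl2, 0 °C to rt
Reagents that add atoms: none
Why: Steglich esterification (carbodiimide activation, DMAP acyl transfer) of the malonic half-ester with the primary alcohol gives the mixed malonate.

**Step 10**
Reactants: 17 (2E)-5-[(2R,3R)-3-{(2R,3Z,6E)-2-[(tert-butyldimethylsilyl)oxy]-7-iodo-3-methylocta-3,6-dien-1-yl}-2-methyloxiran-2-yl]pent-2-enal; 20 tert-butyl 2-(trimethylsilyl)ethyl propanedioate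
Product: 22 2-(trimethylsilyl)ethyl (4S,7S)-7-[(1R,3R,4Z,7E)-3-[(tert-butyldimethylsilyl)oxy]-1-hydroxy-8-iodo-4-methylnona-4,7-dien-1-yl]-7-methyl-2-oxo-4-(2-oxoethyl)oxepane-3-carboxylate, via Michael adduct 21 (not isolated)
Conditions: (R)-2-{bis[3,5-bis(trifluoromethyl)phenyl][(trimethylsilyl)oxy]methyl}pyrrolidine (20 mol %), PhCO2H (20 mol %), CH2Cl2, 0 °C to rt; then BF3·OEt2 (promoter), −78 to −40 °C
Reagents that add atoms: none
Why: Proposed new method: the prolinol silyl ether forms the E,s-trans iminium ion of 17 and malonate 20 adds to C1 (C15–C1 bond) from the face left open by the (R)-catalyst; BF3·OEt2 then activates the 11,12-epoxide, the carbonyl oxygen of the tert-butyl ester of 21 attacks the tertiary C12 with inversion (O–C12 bond), and the dialkoxycarbenium ion loses isobutene. The closest known reactions are the amine-catalysed Michael addition of malonates to enals and the Lewis-acid opening of epoxides by tert-butyl esters and carbonates, which have not been telescoped into a formal [4+3] annulation giving an ε-lactone. The one ring closed is the seven-membered lactone, by 7-exo-tet attack of oxygen on the epoxide with C11 left outside the ring. C1 (S) is set by the catalyst, C12 (S) by stereospecific anti opening of the (11R,12R)-epoxide, which also uncovers the 11R carbinol, and C15 is an inconsequential mixture. The step needs 1,4- over 1,2-addition (secured by iminium activation of a β-monosubstituted enal), attack at C12 over C11 (tertiary and exo versus secondary and 8-endo), and lactonisation over cation–olefin cyclisation or attack by O9 (the C7=C8 bond is deactivated by its allylic silyl ether, O9 carries a bulky TBS group, and only the tert-butyl ester can discharge the cation by loss of isobutene).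

**Step 11**
Reactants: 22 2-(trimethylsilyl)ethyl (4S,7S)-7-[(1R,3R,4Z,7E)-3-[(tert-butyldimethylsilyl)oxy]-1-hydroxy-8-iodo-4-methylnona-4,7-dien-1-yl]-7-methyl-2-oxo-4-(2-oxoethyl)oxepane-3-carboxylate
Product: 23 2-(trimethylsilyl)ethyl (4S,7S)-7-[(1R,3R,4Z,7E)-1-acetoxy-3-[(tert-butyldimethylsilyl)oxy]-8-iodo-4-methylnona-4,7-dien-1-yl]-7-methyl-2-oxo-4-(2-oxoethyl)oxepane-3-carboxylate
Conditions: Ac2O, DMAP (cat.), pyridine, CH2Cl2, 0 °C
Reagents that add atoms: acetic anhydride, CC(=O)OC(C)=O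
Why: DMAP-catalysed acylation of the only free hydroxyl (11-OH) installs the acetate of the target before macrocyclisation, the aldehyde and the malonate C–H being untouched at 0 °C.

**Step 12**
Reactants: 23 2-(trimethylsilyl)ethyl (4S,7S)-7-[(1R,3R,4Z,7E)-1-acetoxy-3-[(tert-butyldimethylsilyl)oxy]-8-iodo-4-methylnona-4,7-dien-1-yl]-7-methyl-2-oxo-4-(2-oxoethyl)oxepane-3-carboxylate
Product: 24 macrocyclic allylic alcohol, 2-(trimethylsilyl)ethyl (1S,9R,11R,12S,4E,7Z)-11-acetoxy-9-[(tert-butyldimethylsilyl)oxy]-3-hydroxycembra-4,7-dien-16,12-olid-17-oate (C3 epimers)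
Conditions: CrCl2 (10 equiv), NiCl2 (cat.), DMSO/THF, rt, high dilution (0.002 M)
Reagents that add atoms: none
Why: Nozaki–Hiyama–Kishi reaction, in which nickel-catalysed formation of the alkenylchromium species from the E-alkenyl iodide (retention of geometry) and its chemoselective addition to the aldehyde close the 14-membered ring at C3–C4 in the presence of esters, lactone and the acidic malonate C–H, the new C3 centre being left uncontrolled and set in steps 13 and 14.

**Step 13**
Reactants: 24 macrocyclic allylic alcohol (C3 epimers)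
Product: 25 macrocyclic enone, 2-(trimethylsilyl)ethyl (1S,9R,11R,12S,4E,7Z)-11-acetoxy-9-[(tert-butyldimethylsilyl)oxy]-3-oxocembra-4,7-dien-16,12-olid-17-oate
Conditions: MnO2 (activated, excess), CH2Cl2, rt
Reagents that add atoms: none
Why: MnO2 oxidises the allylic alcohol epimers selectively and convergently to one cross-conjugated enone under neutral conditions, which spares the malonate C–H and avoids base-induced retro-Michael cleavage of the C1–C15 bond.

**Step 14**
Reactants: 25 macrocyclic enone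
Product: 26 2-(trimethylsilyl)ethyl (1S,3S,9R,11R,12S,4E,7Z)-11-acetoxy-9-[(tert-butyldimethylsilyl)oxy]-3-hydroxycembra-4,7-dien-16,12-olid-17-oate
Conditions: (R)-2-methyl-CBS-oxazaborolidine, catecholborane, toluene/CH2Cl2, −78 °C
Reagents that add atoms: none
Why: Corey–Bakshi–Shibata reduction, in which the (R)-oxazaborolidine–borane complex binds the ketone with the 2-substituted alkenyl arm (C4) as the large and C2H2 as the small group and should deliver hydride to the face that gives the 3S allylic alcohol, with 1,2-selectivity at low temperature.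

**Step 15**
Reactants: 26 2-(trimethylsilyl)ethyl (1S,3S,9R,11R,12S,4E,7Z)-11-acetoxy-9-[(tert-butyldimethylsilyl)oxy]-3-hydroxycembra-4,7-dien-16,12-olid-17-oate
Product: 27 (1S,3S,9R,11R,12S,4E,7Z)-11-acetoxy-3,9-dihydroxycembra-4,7-dien-16,12-olid-17-oic acid
Conditions: [(Me2N)3S][Me3SiF2] (TASF), DMF, 0 °C to rt; aq. NH4Cl work-up
Reagents that add atoms: none
Why: Fluoride cleaves the secondary TBS ether and fragments the 2-(trimethylsilyl)ethyl ester (β-elimination to ethene and Me3SiF) under almost neutral conditions that should leave the acetate, the lactone and the allylic alcohols untouched.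

**Step 16**
Reactants: 27 (1S,3S,9R,11R,12S,4E,7Z)-11-acetoxy-3,9-dihydroxycembra-4,7-dien-16,12-olid-17-oic acid
Product: 29 CNP0183491.1, (1S,3S,9R,11R,12S,4E,7Z)-11-acetoxy-3,9-dihydroxycembra-4,7,15(17)-trien-16,12-olide, via Mannich base 28 (not isolated)
Conditions: (CH2O)n, Et2NH, THF, 50 °C
Reagents that add atoms: formaldehyde, C=O
Why: Mannich reaction of the malonic half-acid at C15 with formaldehyde and Et2NH followed by decarboxylative elimination of the amine, the classical methylenation of α-carboxy lactones, installs the C15=C17 exo-methylene and erases the C15 stereocentre.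

**Compound list**
1 | hex-5-en-1-yne | C#CCCC=C | starting material
2 | but-3-en-2-one | CC(=O)C=C | starting material
3 | dimethyl[(1E)-2-methylhexa-1,5-dien-1-yl]alumane | C[Al](C)/C=C(\C)CCC=C | intermediate (not isolated)
4 | dimethylaluminium (2Z,5E)-6-methyldeca-2,5,9-trien-2-olate | C/C(O[Al](C)C)=C/C/C=C(\C)CCC=C | intermediate (not isolated)
5 | trimethyl{[(2Z,5E)-6-methyldeca-2,5,9-trien-2-yl]oxy}silane | C/C(O[Si](C)(C)C)=C/C/C=C(\C)CCC=C | intermediate
6 | trimethyl{[(2S,3R)-3-{[(2R,3R)-3-(but-3-en-1-yl)-3-methyloxiran-2-yl]methyl}-2-methyloxiran-2-yl]oxy}silane | C[Si](C)(C)O[C@]1(C)O[C@@H]1C[C@H]2O[C@]2(C)CCC=C | intermediate (not isolated)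
7 | (3R)-4-[(2R,3R)-3-(but-3-en-1-yl)-3-methyloxiran-2-yl]-3-hydroxybutan-2-one | CC(=O)[C@H](O)C[C@H]1O[C@]1(C)CCC=C | intermediate
8 | (3R)-4-[(2R,3R)-3-(but-3-en-1-yl)-3-methyloxiran-2-yl]-3-[(tert-butyldimethylsilyl)oxy]butan-2-one | CC(=O)[C@H](O[Si](C)(C)C(C)(C)C)C[C@H]1O[C@]1(C)CCC=C | intermediate
9 | pent-3-yn-1-ol | CC#CCCO | starting material
10 | chlorobis(cyclopentadienyl)[(2E)-5-hydroxypent-2-en-2-yl]zirconium | C/C(=C\CCO)[Zr](Cl)(C1C=CC=C1)C1C=CC=C1 | intermediate (not isolated)
11 | (3E)-4-iodopent-3-en-1-ol | C/C(I)=C\CCO | intermediate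
12 | (2E)-2,5-diiodopent-2-ene | C/C(I)=C\CCI | intermediate
13 | [(3E)-4-iodopent-3-en-1-yl]triphenylphosphonium iodide | C/C(I)=C\CC[P+](c1ccccc1)(c1ccccc1)c1ccccc1.[I-] | intermediate
14 | [(3E)-4-iodopent-3-en-1-ylidene]triphenylphosphorane | C/C(I)=C\CC=P(c1ccccc1)(c1ccccc1)c1ccccc1 | intermediate (not isolated)
15 | tert-butyl{[(2R,3Z,6E)-1-[(2R,3R)-3-(but-3-en-1-yl)-3-methyloxiran-2-yl]-7-iodo-3-methylocta-3,6-dien-2-yl]oxy}dimethylsilane | I/C(C)=C/C/C=C(/C)[C@H](O[Si](C)(C)C(C)(C)C)C[C@H]1O[C@]1(C)CCC=C | intermediate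
16 | (2E)-but-2-enal | C/C=C/C=O | starting material
17 | (2E)-5-[(2R,3R)-3-{(2R,3Z,6E)-2-[(tert-butyldimethylsilyl)oxy]-7-iodo-3-methylocta-3,6-dien-1-yl}-2-methyloxiran-2-yl]pent-2-enal | I/C(C)=C/C/C=C(/C)[C@H](O[Si](C)(C)C(C)(C)C)C[C@H]1O[C@]1(C)CC/C=C/C=O | intermediate
18 | 3-(tert-butoxy)-3-oxopropanoic acid | CC(C)(C)OC(=O)CC(=O)O | starting material
19 | 2-(trimethylsilyl)ethanol | C[Si](C)(C)CCO | starting material
20 | tert-butyl 2-(trimethylsilyl)ethyl propanedioate | CC(C)(C)OC(=O)CC(=O)OCC[Si](C)(C)C | intermediate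
21 | 1-tert-butyl 3-[2-(trimethylsilyl)ethyl] 2-[(3S)-1-{(2R,3R)-3-[(2R,3Z,6E)-2-[(tert-butyldimethylsilyl)oxy]-7-iodo-3-methylocta-3,6-dien-1-yl]-2-methyloxiran-2-yl}-5-oxopentan-3-yl]propanedioate | I/C(C)=C/C/C=C(/C)[C@H](O[Si](C)(C)C(C)(C)C)C[C@H]1O[C@]1(C)CC[C@@H](CC=O)C(C(=O)OC(C)(C)C)C(=O)OCC[Si](C)(C)C | intermediate (not isolated)
22 | 2-(trimethylsilyl)ethyl (4S,7S)-7-[(1R,3R,4Z,7E)-3-[(tert-butyldimethylsilyl)oxy]-1-hydroxy-8-iodo-4-methylnona-4,7-dien-1-yl]-7-methyl-2-oxo-4-(2-oxoethyl)oxepane-3-carboxylate | I/C(C)=C/C/C=C(/C)[C@H](O[Si](C)(C)C(C)(C)C)C[C@@H](O)[C@]1(C)CC[C@@H](CC=O)C(C(=O)OCC[Si](C)(C)C)C(=O)O1 | intermediate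
23 | 2-(trimethylsilyl)ethyl (4S,7S)-7-[(1R,3R,4Z,7E)-1-acetoxy-3-[(tert-butyldimethylsilyl)oxy]-8-iodo-4-methylnona-4,7-dien-1-yl]-7-methyl-2-oxo-4-(2-oxoethyl)oxepane-3-carboxylate | I/C(C)=C/C/C=C(/C)[C@H](O[Si](C)(C)C(C)(C)C)C[C@@H](OC(C)=O)[C@]1(C)CC[C@@H](CC=O)C(C(=O)OCC[Si](C)(C)C)C(=O)O1 | intermediate
24 | 2-(trimethylsilyl)ethyl (1S,9R,11R,12S,4E,7Z)-11-acetoxy-9-[(tert-butyldimethylsilyl)oxy]-3-hydroxycembra-4,7-dien-16,12-olid-17-oate (C3 epimers) | C[Si](C)(C)CCOC(=O)C1C(=O)O[C@@]2(C)CC[C@H]1CC(O)/C(C)=C/C/C=C(/C)[C@H](O[Si](C)(C)C(C)(C)C)C[C@H]2OC(C)=O | intermediate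
25 | 2-(trimethylsilyl)ethyl (1S,9R,11R,12S,4E,7Z)-11-acetoxy-9-[(tert-butyldimethylsilyl)oxy]-3-oxocembra-4,7-dien-16,12-olid-17-oate | C[Si](C)(C)CCOC(=O)C1C(=O)O[C@@]2(C)CC[C@H]1CC(=O)/C(C)=C/C/C=C(/C)[C@H](O[Si](C)(C)C(C)(C)C)C[C@H]2OC(C)=O | intermediate
26 | 2-(trimethylsilyl)ethyl (1S,3S,9R,11R,12S,4E,7Z)-11-acetoxy-9-[(tert-butyldimethylsilyl)oxy]-3-hydroxycembra-4,7-dien-16,12-olid-17-oate | C[Si](C)(C)CCOC(=O)C1C(=O)O[C@@]2(C)CC[C@H]1C[C@H](O)/C(C)=C/C/C=C(/C)[C@H](O[Si](C)(C)C(C)(C)C)C[C@H]2OC(C)=O | intermediate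
27 | (1S,3S,9R,11R,12S,4E,7Z)-11-acetoxy-3,9-dihydroxycembra-4,7-dien-16,12-olid-17-oic acid | OC(=O)C1C(=O)O[C@@]2(C)CC[C@H]1C[C@H](O)/C(C)=C/C/C=C(/C)[C@H](O)C[C@H]2OC(C)=O | intermediate
28 | 15-[(diethylamino)methyl] derivative of 27 (Mannich base) | CCN(CC)CC1(C(=O)O)C(=O)O[C@@]2(C)CC[C@H]1C[C@H](O)/C(C)=C/C/C=C(/C)[C@H](O)C[C@H]2OC(C)=O | intermediate (not isolated)
29 | CNP0183491.1, (1S,3S,9R,11R,12S,4E,7Z)-11-acetoxy-3,9-dihydroxycembra-4,7,15(17)-trien-16,12-olide | C=C1C(=O)O[C@@]2(C)CC[C@H]1C[C@H](O)/C(C)=C/C/C=C(/C)[C@H](O)C[C@H]2OC(C)=O | target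

**Step count and risks**
Total step count: 16. Longest linear sequence: 12 steps (steps 1, 2, 3, 7, 8, 10, 11, 12, 13, 14, 15, 16).

Step 10 (bears the label). What may go wrong: the seven-membered closure by the ester carbonyl may be outrun by a 1,2-hydride shift of the activated epoxide (Meinwald rearrangement) or by cation–olefin cyclisation onto the C7=C8 bond. Fallback with known chemistry, setting out from 17 and returning at 22: 17 is combined under the same amine catalysis with prop-2-en-1-yl 2-(trimethylsilyl)ethyl propanedioate F1 (made from commercial allyl hydrogen malonate and 19 with DCC/DMAP) and the allyl-ester Michael adduct F2 is isolated. Pd(PPh3)4 with dimedone as allyl acceptor then frees the malonic half-acid F3 without touching the epoxide. Catalytic camphorsulfonic acid in CH2Cl2 at 0 °C closes the lactone by the long-established Brønsted-acid opening of an epoxide by a free carboxylic acid (attack at the tertiary C12 with inversion), which gives 22.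

Step 12. What may go wrong: intermolecular coupling to oligomers, or protonolysis of the alkenyl–metal bond before ring closure. Fallback, setting out from 23 and returning at 25: 23 is oxidised (NaClO2, NaH2PO4, 2-methylbut-2-ene) to the carboxylic acid F4, which 2,2'-dipyridyl disulfide and PPh3 convert into the S-(pyridin-2-yl) thioester F5. The zirconium/nickel-mediated thioester–alkenyl iodide ketone coupling (NiBr2(dtbbpy), Cp2ZrCl2, Zn, high dilution) then closes the ring directly to enone 25, so that step 13 is no longer needed.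

Step 2. What may go wrong: incomplete enantioface control in the oxidation of the enol ether (C9), or hydrolysis of the enol ether before it is oxidised. Fallback from the chiral pool, setting out from 3 and returning at 8: 3 is converted with n-BuLi into the lithium alanate F6, which opens (R)-glycidyl 4-methoxybenzyl ether at its terminal carbon to give the homoallylic alcohol F7 with C9 already fixed. Silylation (TBSCl, imidazole) gives the silyl ether F8, and Shi epoxidation of its only trisubstituted olefin gives the epoxide F9. DDQ removes the 4-methoxybenzyl group to give the primary alcohol F10, Dess–Martin oxidation gives the aldehyde F11, MeMgBr at −78 °C gives the secondary alcohol F12, and a second Dess–Martin oxidation gives 8.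

**Further compounds**
F1 | step 10 | prop-2-en-1-yl 2-(trimethylsilyl)ethyl propanedioate | C=CCOC(=O)CC(=O)OCC[Si](C)(C)C
F2 | step 10 | 1-(prop-2-en-1-yl) 3-[2-(trimethylsilyl)ethyl] 2-[(3S)-1-{(2R,3R)-3-[(2R,3Z,6E)-2-[(tert-butyldimethylsilyl)oxy]-7-iodo-3-methylocta-3,6-dien-1-yl]-2-methyloxiran-2-yl}-5-oxopentan-3-yl]propanedioate | I/C(C)=C/C/C=C(/C)[C@H](O[Si](C)(C)C(C)(C)C)C[C@H]1O[C@]1(C)CC[C@@H](CC=O)C(C(=O)OCC=C)C(=O)OCC[Si](C)(C)C
F3 | step 10 | malonic half-acid of F2 (allyl ester replaced by CO2H) | I/C(C)=C/C/C=C(/C)[C@H](O[Si](C)(C)C(C)(C)C)C[C@H]1O[C@]1(C)CC[C@@H](CC=O)C(C(=O)O)C(=O)OCC[Si](C)(C)C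
F4 | step 12 | carboxylic acid from 23 (CH2CHO oxidised to CH2CO2H) | I/C(C)=C/C/C=C(/C)[C@H](O[Si](C)(C)C(C)(C)C)C[C@@H](OC(C)=O)[C@]1(C)CC[C@@H](CC(=O)O)C(C(=O)OCC[Si](C)(C)C)C(=O)O1
F5 | step 12 | S-(pyridin-2-yl) thioester of F4 | I/C(C)=C/C/C=C(/C)[C@H](O[Si](C)(C)C(C)(C)C)C[C@@H](OC(C)=O)[C@]1(C)CC[C@@H](CC(=O)Sc2ccccn2)C(C(=O)OCC[Si](C)(C)C)C(=O)O1
F6 | step 2 | lithium butyl(dimethyl)[(1E)-2-methylhexa-1,5-dien-1-yl]aluminate | [Li+].CCCC[Al-](C)(C)/C=C(\C)CCC=C
F7 | step 2 | (2R,4E)-1-[(4-methoxybenzyl)oxy]-5-methylnona-4,8-dien-2-ol | COc1ccc(COC[C@H](O)C/C=C(\C)CCC=C)cc1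
F8 | step 2 | tert-butyl{[(2R,4E)-1-[(4-methoxybenzyl)oxy]-5-methylnona-4,8-dien-2-yl]oxy}dimethylsilane | COc1ccc(COC[C@H](O[Si](C)(C)C(C)(C)C)C/C=C(\C)CCC=C)cc1
F9 | step 2 | tert-butyl{[(2R)-1-[(2R,3R)-3-(but-3-en-1-yl)-3-methyloxiran-2-yl]-3-[(4-methoxybenzyl)oxy]propan-2-yl]oxy}dimethylsilane | COc1ccc(COC[C@H](O[Si](C)(C)C(C)(C)C)C[C@H]2O[C@]2(C)CCC=C)cc1
F10 | step 2 | (2R)-3-[(2R,3R)-3-(but-3-en-1-yl)-3-methyloxiran-2-yl]-2-[(tert-butyldimethylsilyl)oxy]propan-1-ol | OC[C@H](O[Si](C)(C)C(C)(C)C)C[C@H]1O[C@]1(C)CCC=C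
F11 | step 2 | (2R)-3-[(2R,3R)-3-(but-3-en-1-yl)-3-methyloxiran-2-yl]-2-[(tert-butyldimethylsilyl)oxy]propanal | O=C[C@H](O[Si](C)(C)C(C)(C)C)C[C@H]1O[C@]1(C)CCC=C
F12 | step 2 | (3R)-4-[(2R,3R)-3-(but-3-en-1-yl)-3-methyloxiran-2-yl]-3-[(tert-butyldimethylsilyl)oxy]butan-2-ol (C2 epimers) | CC(O)[C@H](O[Si](C)(C)C(C)(C)C)C[C@H]1O[C@]1(C)CCC=C
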